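## Structural features

12 is a flavone: ring A and the pyranone ring C share the C4a–C8a bond, and C2 is joined through C2–C1' to a separate benzene ring B. There is no stereocentre, so no stereocentres stand next to each other and the whole problem is constitutional: four hydroxyl and four methoxy groups must each reach the right carbon. Ring A is hexasubstituted (5-OH, 6-OMe, 7-OH, 8-OMe, C4a, C8a), C3 carries a methoxy group, and ring B is a 2',5'-dihydroxy-4'-methoxyphenyl group, that is a hydroquinone. The fragile parts are this hydroquinone, which air oxidises to the quinone once it is deprotonated, and the oxygen on C2' in any open-chain 1,3-diketone precursor. If that oxygen is set free, it closes onto the far carbonyl and builds the isomeric pyranone on ring B. The real difficulty is the alternating OH/OMe pattern on a fully substituted ring A, together with telling four phenols from four methyl ethers. The feature used here is that 6-OMe, 7-O and 8-OMe form the syringyl pattern, that C8a lies ortho to 8-OMe and para to 6-OMe, and that the two ortho C–H of a syringoyl group are equivalent. Ring C can therefore be closed by oxidative O1–C8a bond formation, and the one C–H then left on ring A (C5) lies peri to the C4 carbonyl, where a directed oxygenation can reach it.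

## Logic of the disconnections

12 ⇒ 11. The three ester C–O bonds (acetyl on O7, pivaloyl on O2' and O5') are cut. The phenols are carried as electron-withdrawing esters because all oxidative steps need deactivated rings, and one transesterification removes them together. The forward step must keep oxygen away from the ring-B hydroquinone anion.

11 ⇒ 9. The C5–O bond is cut. C5–H is the only C–H of ring A and lies peri to the C4 carbonyl, so a carbonyl-directed C–H oxygenation can install it last, through the transient ester 10. The gain is that ring A never has to be a pentaoxygenated benzene. The forward step needs an oxidant that leaves the ester-bearing rings and the C2–C3 enol ether alone.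

9 ⇒ 8. The O1–C8a bond is cut, which opens ring C to an open-chain 2-methoxy-1,3-diketone. This turns the flavone into two simple aryl halves at the correct oxidation level and uses the symmetry of the syringoyl ring. The forward step is an oxidative O-aryl closure that must choose ring A over ring B and must not over-oxidise.

8 ⇒ 7 + 3. The C3–C4 bond is cut (flavone numbering), a Claisen-type C-acylation of a ketone by an aroyl chloride. The cut is convergent, and the C3 methoxy group is already present in the ketone. The forward step needs C- over O-acylation and no acyl transfer from O2' to the enolate, which is why the ketone carries pivaloyl and not acetyl groups.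

7 ⇒ 6. The two pivaloyl C–O bonds on O2' and O5' are cut. This leaves a free dihydroxy ketone that one acylation can make. The forward step must esterify both phenols, including the one hydrogen-bonded to the ketone.

6 ⇒ 4 + 5. The aryl–carbonyl bond C1'–C(=O) is cut. The acyl group enters para to the methoxy group and ortho to a hydroxyl of 4, so ring B comes from two cheap compounds. The forward acylation must go to that carbon and not to the one ortho to the other hydroxyl.

3 ⇒ 2. The acyl C–Cl bond is cut. The acid is the stable, storable form of the ring-A half. The forward step must leave the aryl acetate intact.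

2 ⇒ 1. The acetyl C–O bond is cut. This leaves a commercial acid that already holds the 6-OMe/7-O/8-OMe triad. The forward step is a routine acetylation of the single phenol.

## Other disconnections considered

Alternative 1: Ring C would be cut at C3–C4 and O1–C2, so that the key step would deliver 5,7-bis(benzyloxy)-2-[2,5-bis(benzyloxy)-4-methoxyphenyl]-3,6,8-trimethoxy-4H-chromen-4-one (A1) from ring A supplied as a masked salicylate, 5,7-bis(benzyloxy)-6,8-dimethoxy-2,2-dimethyl-4H-1,3-benzodioxin-4-one (A2), and from the ring-B ketone 1-[2,5-bis(benzyloxy)-4-methoxyphenyl]-2-methoxyethan-1-one (A3). In the forward key step the lithium enolate of A3 would add to the dioxinone carbonyl of A2, the acetal would collapse and free the ring-A phenoxide, and acid would close O1–C2 by cyclodehydration to A1; hydrogenolysis of the four benzyl ethers of A1 would then give 12. In favour: both ring-C bonds come from polar reactions of well-understood type, only one phenoxide is available so the direction of closure is not in doubt, no oxidation is needed, and the final deprotection is neutral and reductive, which suits the hydroquinone. On mechanistic security, on regiochemical certainty and on the mildness of the last step this alternative is the better plan. Against: A2 derives from a pentaoxygenated benzoic acid in which five oxygens must be differentiated on a hexasubstituted ring, which means a long linear aromatic sequence with a regiochemical question at almost every step, and the dioxinone carbonyl of A2 is flanked by two ortho substituents and fed by five donors, so the enolate addition is expected to be slow. Comparison: the chosen plan takes ring A from 1 in two steps and is shorter overall, but it pays with one unprecedented step and a late C–H oxidation, whereas the route through A1 is longer and safer.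

Alternative 2: Ring A would be cut at C7–C8 and C4a–C5 and built onto a finished pyranone, so that the key step would deliver 2-[2,5-bis(benzyloxy)-4-methoxyphenyl]-5,7-dihydroxy-3,6,8-trimethoxy-4H-chromen-4-one (A4) from 2-[2,5-bis(benzyloxy)-4-methoxyphenyl]-3-methoxy-6-(methoxymethyl)-4H-pyran-4-one (A5) and the three-carbon partner dimethyl methoxymalonate (A6), with A5 itself derived from kojic acid (A7). In the forward key step the dienolate of A5 would be acylated at the methoxymethyl carbon by A6, the α-carbon of the same dienolate system (the future C4a) would then attack the second ester, and enolisation would give A4; hydrogenolysis of the two benzyl ethers of A4 would end the route at 12. In favour: the whole oxygen pattern of ring A arises by construction, since 8-OMe comes from the side chain of A5, 6-OMe from A6, and 5-OH and 7-OH from the two ester carbonyls of A6, so that no aromatic substitution, no C–H oxidation and no protection of ring A are needed. On structural logic this alternative is the equal of the chosen plan or better. Against: A5 must first be made from A7 by two O-methylations and an arylation at the pyranone carbon next to the ring oxygen, and the annulation is itself without close precedent, because γ-acylation of a pyranone dienolate must be followed by an α-selective Claisen closure. Comparison: in novelty risk the route through A4 is no safer than the chosen plan, and in step count it is expected to be similar or slightly longer.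

Alternative 3: Ring C would be cut at O1–C2 with C3 functionalised in the same step, so that the key step would deliver 2-[5,7-bis(benzyloxy)-3-iodo-6,8-dimethoxy-4-oxo-4H-chromen-2-yl]-5-methoxy-1,4-phenylene diacetate (A8) from the symmetrical ynone 2-[3-oxo-3-(2,4,6-tris(benzyloxy)-3,5-dimethoxyphenyl)prop-1-yn-1-yl]-5-methoxy-1,4-phenylene diacetate (A9). In the forward key step an electrophilic iodine reagent would activate the alkyne of A9, one of the two equivalent ortho benzyloxy oxygens would attack C2 in a 6-endo-dig closure, and the oxonium ion would lose its benzyl group as the chloride to give A8. In favour: iodocyclisation of ortho-alkoxyaryl ynones is an established reaction class, the symmetry of ring A removes any choice between ortho oxygens, the conditions are mild and non-basic, and the acetates keep O2' from attacking the alkyne. On precedent for the ring closure this alternative is better than the chosen plan, and in its use of a symmetrical ring A it is the equal. Against: C3 of A8 ends as an iodide, and its exchange for methoxy at a carbon flanked by the C2 aryl group and the C4 carbonyl needs a copper-mediated methoxylation under basic conditions that strip the acetates, or a borylation, oxidation and methylation sequence; the ring-A unit of A9 is again a pentaoxygenated, fully substituted benzene that takes many steps to make. Comparison: the chosen plan has the C3 methoxy group in place from 5 and needs no pentaoxygenated benzene, so it is clearly shorter, whereas the route through A8 is the more certain in its key step.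

Key step: step 6

Remark on the chemistry: an acetate on O2' of the diketone would lie within reach of the enolate carbon and oxygen and would act as an internal acyl donor under the enolising conditions of steps 5 and 6 (Baker–Venkataraman-type transfer, then closure of the wrong pyranone). The two ring-B phenols are therefore carried as pivalates. The skeletons of 8 and 9 are unchanged, and the 7-O-acetate on ring A is kept.

Remark on the structures: the connectivity of 8 and 9 agrees atom by atom with the numbering of 12. The attacked carbon is ortho to the future 8-OMe and para to the future 6-OMe. Flavone numbering (O1, C2 to C8a, primed ring B) is used for all intermediates.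

## Route

Step 1
Reactants: 1 syringic acid (4-hydroxy-3,5-dimethoxybenzoic acid)
Product: 2 4-acetoxy-3,5-dimethoxybenzoic acid
Conditions: Ac2O, pyridine, 0 °C to rt; then H2O, aq. HCl
Reagents that add atoms: acetic anhydride, CC(=O)OC(C)=O
Why: O-acetylation of the only phenol; the acetate is small enough to sit between two methoxy groups and later protects O7 against oxidation in steps 6 and 7.

Step 2
Reactants: 2 4-acetoxy-3,5-dimethoxybenzoic acid
Product: 3 4-acetoxy-3,5-dimethoxybenzoyl chloride
Conditions: (COCl)2, DMF (cat.), CH2Cl2, 0 °C to rt; evaporate
Reagents that add atoms: oxalyl chloride, O=C(Cl)C(=O)Cl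
Why: Acid chloride formation through the Vilsmeier-type chloroiminium catalyst; the aryl acetate is inert and the crude chloride should be used directly.

Step 3
Reactants: 4 methoxyhydroquinone (2-methoxybenzene-1,4-diol); 5 methoxyacetic acid
Product: 6 1-(2,5-dihydroxy-4-methoxyphenyl)-2-methoxyethan-1-one
Conditions: BF3·OEt2 (neat), 80–90 °C; then aq. NaOAc
Reagents that add atoms: none
Why: BF3-promoted Friedel–Crafts acylation of a phenol by a carboxylic acid (O-acylation and Fries-type migration); the acyl group should enter at the carbon ortho to the 4-OH and para to the methoxy group, a resorcinol-type position, as in the known acetylation of the same diol.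

Step 4
Reactants: 6 1-(2,5-dihydroxy-4-methoxyphenyl)-2-methoxyethan-1-one
Product: 7 1-[4-methoxy-2,5-bis(pivaloyloxy)phenyl]-2-methoxyethan-1-one
Conditions: t-BuCOCl, Et3N, DMAP (cat.), CH2Cl2, 0 °C to rt
Reagents that add atoms: pivaloyl chloride, CC(C)(C)C(=O)Cl
Why: Esterification of both phenols; the pivalates deactivate ring B for step 6 and are too hindered to transfer to the neighbouring enolate in step 5.

Step 5
Reactants: 7 1-[4-methoxy-2,5-bis(pivaloyloxy)phenyl]-2-methoxyethan-1-one; 3 4-acetoxy-3,5-dimethoxybenzoyl chloride
Product: 8 1-(4-acetoxy-3,5-dimethoxyphenyl)-2-methoxy-3-[4-methoxy-2,5-bis(pivaloyloxy)phenyl]propane-1,3-dione (racemic at C2, enolisable)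
Conditions: MgBr2·OEt2, iPr2NEt, CH2Cl2, 0 °C to rt; then cold 1 M HCl
Reagents that add atoms: none
Why: Claisen-type C-acylation under soft enolisation: Mg2+ chelated between the ketone oxygen and the α-methoxy group acidifies the CH2 so that the amine forms the magnesium enolate in the presence of the acid chloride, which traps it at carbon. The product rests as the magnesium diketonate until the acid quench; its C2 centre is of no consequence because it is lost in step 6.

Step 6
Reactants: 8 1-(4-acetoxy-3,5-dimethoxyphenyl)-2-methoxy-3-[4-methoxy-2,5-bis(pivaloyloxy)phenyl]propane-1,3-dione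
Product: 9 7-acetoxy-3,6,8-trimethoxy-2-[4-methoxy-2,5-bis(pivaloyloxy)phenyl]-4H-chromen-4-one
Conditions: graphite anode, Pt cathode, undivided cell, constant current, Bu4NBF4, (CF3)2CHOH/CH2Cl2, 2,6-lutidine, rt
Reagents that add atoms: none
Why: Proposed new method: 2,6-lutidine converts part of 8 into its enolate, which should be oxidised at the carbon anode well below the potential of either ester-deactivated arene to the 2-methoxy-1,3-dioxo radical, with spin on the central carbon (the future C3) and on both oxygens. Attack through carbon on either ring would need a four-membered ring, so the only feasible closure is that of the ring-B-side oxygen onto an ortho carbon of ring A, a six-membered closure onto an arene (formally 6-endo, the C4a–C8a bond lying inside the new ring C). The cyclohexadienyl radical so formed is stabilised by 8-OMe, 6-OMe and the C4 acyl group; it gives up a second electron and a proton to lutidine to restore the arene, while protons are reduced to H2 at the cathode. The closest known types are the anodic dehydrogenative lactonisation of biaryl-2-carboxylic acids to benzocoumarins and the oxidative cyclisation of 1,3-dicarbonyl radicals onto arenes; an O-aryl closure of a diketone enol to a flavone has not been shown. No stereocentre is formed and the C2 centre of 8 disappears. The step needs ring A to be chosen over C6' of ring B: the attacked carbon of ring A has methoxy groups ortho and para, whereas C6' is meta to its only methoxy group and flanked by a pivalate, and the two ortho carbons of ring A are equivalent, so only one flavone can arise from ring A. Over-oxidation should be limited by charge control, because 9 no longer has the easily oxidised enolate.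

Step 7
Reactants: 9 7-acetoxy-3,6,8-trimethoxy-2-[4-methoxy-2,5-bis(pivaloyloxy)phenyl]-4H-chromen-4-one
Product: 11 7-acetoxy-5-hydroxy-3,6,8-trimethoxy-2-[4-methoxy-2,5-bis(pivaloyloxy)phenyl]-4H-chromen-4-one, via C5-trifluoroacetate ester 10 (not isolated)
Conditions: [RuCl2(p-cymene)]2 (cat.), PhI(OCOCF3)2, CF3CO2H/(CF3CO)2O, 70 °C; then aq. Na2S2O3, H2O/THF, rt
Reagents that add atoms: [bis(trifluoroacetoxy)iodo]benzene, O=C(OI(OC(=O)C(F)(F)F)c1ccccc1)C(F)(F)F
Why: Ketone-directed ortho C–H oxygenation: the C4 carbonyl guides divalent ruthenium to C5–H (five-membered ruthenacycle), the trivalent iodine reagent oxidises the metal, and C–O reductive elimination gives trifluoroacetate 10, which water hydrolyses after the oxidant is quenched. The reaction type is established for C5–H of flavones and chromones, and the ester-bearing rings should resist the oxidant.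

Step 8
Reactants: 11 7-acetoxy-5-hydroxy-3,6,8-trimethoxy-2-[4-methoxy-2,5-bis(pivaloyloxy)phenyl]-4H-chromen-4-one
Product: 12 5,7,2',5'-tetrahydroxy-3,6,8,4'-tetramethoxyflavone
Conditions: NaOMe, MeOH/THF (degassed), Ar, 0 °C to rt; then degassed 1 M HCl
Reagents that add atoms: none
Why: Methoxide transesterification of the three aryl esters (acetate fast, pivalates more slowly); argon and an acidic quench keep the ring-B hydroquinone anion from air oxidation, and the symmetrical ring A makes any Wessely–Moser-type ring opening and reclosure degenerate.

## Compound list

1 | syringic acid (4-hydroxy-3,5-dimethoxybenzoic acid) | COc1cc(C(=O)O)cc(OC)c1O | starting material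
2 | 4-acetoxy-3,5-dimethoxybenzoic acid | COc1cc(C(=O)O)cc(OC)c1OC(C)=O | intermediate
3 | 4-acetoxy-3,5-dimethoxybenzoyl chloride | COc1cc(C(=O)Cl)cc(OC)c1OC(C)=O | intermediate
4 | methoxyhydroquinone (2-methoxybenzene-1,4-diol) | COc1cc(O)ccc1O | starting material
5 | methoxyacetic acid | COCC(=O)O | starting material
6 | 1-(2,5-dihydroxy-4-methoxyphenyl)-2-methoxyethan-1-one | COCC(=O)c1cc(O)c(OC)cc1O | intermediate
7 | 1-[4-methoxy-2,5-bis(pivaloyloxy)phenyl]-2-methoxyethan-1-one | COCC(=O)c1cc(OC(=O)C(C)(C)C)c(OC)cc1OC(=O)C(C)(C)C | intermediate
8 | 1-(4-acetoxy-3,5-dimethoxyphenyl)-2-methoxy-3-[4-methoxy-2,5-bis(pivaloyloxy)phenyl]propane-1,3-dione (racemic at C2) | COc1cc(C(=O)C(OC)C(=O)c2cc(OC(=O)C(C)(C)C)c(OC)cc2OC(=O)C(C)(C)C)cc(OC)c1OC(C)=O | intermediate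
9 | 7-acetoxy-3,6,8-trimethoxy-2-[4-methoxy-2,5-bis(pivaloyloxy)phenyl]-4H-chromen-4-one | COc1cc(OC(=O)C(C)(C)C)c(-c2oc3c(OC)c(OC(C)=O)c(OC)cc3c(=O)c2OC)cc1OC(=O)C(C)(C)C | intermediate
10 | 7-acetoxy-3,6,8-trimethoxy-2-[4-methoxy-2,5-bis(pivaloyloxy)phenyl]-5-(trifluoroacetoxy)-4H-chromen-4-one | COc1cc(OC(=O)C(C)(C)C)c(-c2oc3c(OC)c(OC(C)=O)c(OC)c(OC(=O)C(F)(F)F)c3c(=O)c2OC)cc1OC(=O)C(C)(C)C | intermediate
11 | 7-acetoxy-5-hydroxy-3,6,8-trimethoxy-2-[4-methoxy-2,5-bis(pivaloyloxy)phenyl]-4H-chromen-4-one | COc1cc(OC(=O)C(C)(C)C)c(-c2oc3c(OC)c(OC(C)=O)c(OC)c(O)c3c(=O)c2OC)cc1OC(=O)C(C)(C)C | intermediate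
12 | 5,7,2',5'-tetrahydroxy-3,6,8,4'-tetramethoxyflavone | COc1cc(O)c(-c2oc3c(OC)c(O)c(OC)c(O)c3c(=O)c2OC)cc1O | target

## Step count and least certain steps

Total step count: 8. Longest linear sequence: 6 steps (steps 3 to 8, from 4 and 5); the ring-A branch (steps 1 and 2) joins at step 5.

Step 6 (key step). The most likely failure is that the enolate radical is oxidised further to the cation at the central carbon and captured by solvent, or that it dimerises, before the oxygen can add to an arene carbon that the neighbouring carbonyl deactivates. Partial closure onto ring B is the second risk. The fallback makes the same O1–C8a bond by known chemistry, a copper-catalysed intramolecular O-arylation of a 1-(2-bromoaryl)-1,3-diketone. It sets out from 2 and returns at 9. Bromination of 2 (NBS, MeCN, rt) at one of the two equivalent free carbons, each ortho to one methoxy group and para to the other, should give 4-acetoxy-2-bromo-3,5-dimethoxybenzoic acid F1. (COCl)2 with catalytic DMF converts it into 4-acetoxy-2-bromo-3,5-dimethoxybenzoyl chloride F2. Acylation of 7 under the conditions of step 5 gives 1-(4-acetoxy-2-bromo-3,5-dimethoxyphenyl)-2-methoxy-3-[4-methoxy-2,5-bis(pivaloyloxy)phenyl]propane-1,3-dione F3. CuI (cat.), 1,10-phenanthroline and anhydrous K3PO4 in toluene at 90 °C should then close the enolate oxygen onto the C–Br carbon (Ullmann-type, monovalent copper) to give 9. The fallback costs one step more.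

Step 5. The most likely failures are O-acylation of the enolate, a second acylation of the product diketonate, or slow acyl migration from O2' within the chelated diketonate. The fallback replaces the Claisen-type acylation by aldol addition and oxidation. It sets out from 7 and returns at 8. The lithium enolate of 7 (LiN(SiMe3)2, THF, −78 °C) is added to 4-acetoxy-3,5-dimethoxybenzaldehyde F4 (from commercial syringaldehyde, Ac2O, pyridine) and quenched cold with AcOH. This gives 3-(4-acetoxy-3,5-dimethoxyphenyl)-3-hydroxy-2-methoxy-1-[4-methoxy-2,5-bis(pivaloyloxy)phenyl]propan-1-one F5 as a mixture of diastereomers. Dess–Martin periodinane (NaHCO3, CH2Cl2) oxidises it to 8.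

Step 7. The most likely failures are slow cyclometalation at C5 because of the adjacent 6-OMe, or partial acidolysis of the esters in the hot trifluoroacetic medium followed by oxidative degradation of freed phenols. The fallback replaces directed C–H oxygenation by halogenation, borylation and oxidation. It sets out from 9 and returns at 11. Electrophilic bromination (NBS, MeCN) should go to C5, which has methoxy groups ortho and para to it, whereas on ring B only C3' has a methoxy group next to it and both free positions are flanked by pivalates. The product is 7-acetoxy-5-bromo-3,6,8-trimethoxy-2-[4-methoxy-2,5-bis(pivaloyloxy)phenyl]-4H-chromen-4-one F6. Miyaura borylation (B2pin2, Pd(OAc)2, SPhos, KOAc, dioxane, 90 °C) gives 7-acetoxy-3,6,8-trimethoxy-2-[4-methoxy-2,5-bis(pivaloyloxy)phenyl]-5-(4,4,5,5-tetramethyl-1,3,2-dioxaborolan-2-yl)-4H-chromen-4-one F7. Oxidation with NaBO3·4H2O in THF/H2O gives 11; any ester lost on the way converges in step 8.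

Step 3. The most likely failures are acylation at the carbon ortho to the other hydroxyl, arrest at the O-acyl stage, or ether cleavage by hot BF3. The fallback is a Houben–Hoesch reaction, which uses a nitrile electrophile under milder acid. It sets out from 4 and returns at 6. Methoxyacetonitrile, ZnCl2 and HCl gas in Et2O at 0 °C should give 1-(2,5-dihydroxy-4-methoxyphenyl)-2-methoxyethan-1-iminium chloride F8 at the same resorcinol-type carbon. Heating in water hydrolyses it to 6.

## Further compounds

F1 | step 6 | 4-acetoxy-2-bromo-3,5-dimethoxybenzoic acid | COc1cc(C(=O)O)c(Br)c(OC)c1OC(C)=O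
F2 | step 6 | 4-acetoxy-2-bromo-3,5-dimethoxybenzoyl chloride | COc1cc(C(=O)Cl)c(Br)c(OC)c1OC(C)=O
F3 | step 6 | 1-(4-acetoxy-2-bromo-3,5-dimethoxyphenyl)-2-methoxy-3-[4-methoxy-2,5-bis(pivaloyloxy)phenyl]propane-1,3-dione (racemic at C2) | COc1cc(C(=O)C(OC)C(=O)c2cc(OC(=O)C(C)(C)C)c(OC)cc2OC(=O)C(C)(C)C)c(Br)c(OC)c1OC(C)=O
F4 | step 5 | 4-acetoxy-3,5-dimethoxybenzaldehyde | COc1cc(C=O)cc(OC)c1OC(C)=O
F5 | step 5 | 3-(4-acetoxy-3,5-dimethoxyphenyl)-3-hydroxy-2-methoxy-1-[4-methoxy-2,5-bis(pivaloyloxy)phenyl]propan-1-one (mixture of diastereomers, racemic) | COc1cc(C(O)C(OC)C(=O)c2cc(OC(=O)C(C)(C)C)c(OC)cc2OC(=O)C(C)(C)C)cc(OC)c1OC(C)=O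
F6 | step 7 | 7-acetoxy-5-bromo-3,6,8-trimethoxy-2-[4-methoxy-2,5-bis(pivaloyloxy)phenyl]-4H-chromen-4-one | COc1cc(OC(=O)C(C)(C)C)c(-c2oc3c(OC)c(OC(C)=O)c(OC)c(Br)c3c(=O)c2OC)cc1OC(=O)C(C)(C)C
F7 | step 7 | 7-acetoxy-3,6,8-trimethoxy-2-[4-methoxy-2,5-bis(pivaloyloxy)phenyl]-5-(4,4,5,5-tetramethyl-1,3,2-dioxaborolan-2-yl)-4H-chromen-4-one | COc1cc(OC(=O)C(C)(C)C)c(-c2oc3c(OC)c(OC(C)=O)c(OC)c(B4OC(C)(C)C(C)(C)O4)c3c(=O)c2OC)cc1OC(=O)C(C)(C)C
F8 | step 3 | 1-(2,5-dihydroxy-4-methoxyphenyl)-2-methoxyethan-1-iminium chloride | COCC(=[NH2+])c1cc(O)c(OC)cc1O.[Cl-]
A1 | alternative 1 | 5,7-bis(benzyloxy)-2-[2,5-bis(benzyloxy)-4-methoxyphenyl]-3,6,8-trimethoxy-4H-chromen-4-one | COc1cc(OCc2ccccc2)c(-c2oc3c(OC)c(OCc4ccccc4)c(OC)c(OCc4ccccc4)c3c(=O)c2OC)cc1OCc1ccccc1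
A2 | alternative 1 | 5,7-bis(benzyloxy)-6,8-dimethoxy-2,2-dimethyl-4H-1,3-benzodioxin-4-one | CC1(C)OC(=O)c2c(OCc3ccccc3)c(OC)c(OCc3ccccc3)c(OC)c2O1
A3 | alternative 1 | 1-[2,5-bis(benzyloxy)-4-methoxyphenyl]-2-methoxyethan-1-one | COCC(=O)c1cc(OCc2ccccc2)c(OC)cc1OCc1ccccc1
A4 | alternative 2 | 2-[2,5-bis(benzyloxy)-4-methoxyphenyl]-5,7-dihydroxy-3,6,8-trimethoxy-4H-chromen-4-one | COc1cc(OCc2ccccc2)c(-c2oc3c(OC)c(O)c(OC)c(O)c3c(=O)c2OC)cc1OCc1ccccc1
A5 | alternative 2 | 2-[2,5-bis(benzyloxy)-4-methoxyphenyl]-3-methoxy-6-(methoxymethyl)-4H-pyran-4-one | COCc1cc(=O)c(OC)c(-c2cc(OCc3ccccc3)c(OC)cc2OCc2ccccc2)o1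
A6 | alternative 2 | dimethyl methoxymalonate | COC(C(=O)OC)C(=O)OC
A7 | alternative 2 | kojic acid (5-hydroxy-2-(hydroxymethyl)-4H-pyran-4-one) | OCc1cc(=O)c(O)co1
A8 | alternative 3 | 2-[5,7-bis(benzyloxy)-3-iodo-6,8-dimethoxy-4-oxo-4H-chromen-2-yl]-5-methoxy-1,4-phenylene diacetate | COc1cc(OC(C)=O)c(-c2oc3c(OC)c(OCc4ccccc4)c(OC)c(OCc4ccccc4)c3c(=O)c2I)cc1OC(C)=O
A9 | alternative 3 | 2-[3-oxo-3-(2,4,6-tris(benzyloxy)-3,5-dimethoxyphenyl)prop-1-yn-1-yl]-5-methoxy-1,4-phenylene diacetate | COc1cc(OC(C)=O)c(C#CC(=O)c2c(OCc3ccccc3)c(OC)c(OCc3ccccc3)c(OC)c2OCc2ccccc2)cc1OC(C)=O
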